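**Labels used throughout.** Chain carbons: C1 = CH2 of ring A, C2 = spiro carbon, C3 = CH of ring B, C4 = exocyclic CH2, C5 and C6 = C2 and C3 of the benzofuran (ring C). O_A, O_B, O_C are the ring oxygens. Rings A and B are the two dihydrobenzofurans, ring C is the aromatic benzofuran. By CIP analysis of the given SMILES the target is C2 (R), C3 (S), with C4 and O_A on the same face of ring B.

## The problem

Three 3-methylbutanoyl-phloroglucinol units hang on a six-carbon chain: aryl A on C1, aryl B on C3, aryl C on C6. Rings A and B share C2 as a bis-benzannulated 1,6-dioxaspiro[4.4]nonane; ring C is a 2-substituted benzofuran. The ring oxygens differ in kind: O_A and O_B are the phenol oxygens ortho to the acyl group, O_C is the oxygen para to it. In each unit a second hydroxyl flanks the point of attachment and could close the wrong ring. There are two stereocentres. C3 is benzylic and sits next to the ketal carbon, so any intermediate with C2 as a ketone or oxocarbenium ion can lose H3, by enolization or by aromatization of ring B. The spiro centre C2 can be epimerized by ring opening, so C3 can control C2 but not the reverse. Free acylphloroglucinols are carbon nucleophiles at their remaining ring CH, and the free spiroketal should not see acid, which could open it towards para-oxygen isomers.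

The feature that the plan uses: C2 carries two oxygens and C1 two hydrogens, so C1–C2 is at the oxidation level of an alkyne. C3 is then a propargylic carbon bearing aryl B, whose ortho oxygen O_B lies five atoms from C2. C5=C6 is likewise a hydrated alkyne. The whole chain is hexa-1,5-diyn-3-ol with aryl B in place of the hydroxyl.

## Retrosynthesis

**19 to 18.** The four O–benzyl bonds at the para oxygens of rings A and B and at both phenols of ring C are cut last. While they are in place only the ortho-to-acyl hydroxyls of A and B can enter the ketal. Benzyl is chosen over acid-labile groups because hydrogenolysis is neutral. The 6-hydroxyls of A and B stay free, so closing the ketal never costs the acyl hydrogen bond.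

**18 to 16 + 5.** Ring A is cut at C1–C(aryl A) and C2–O_A. The neighbouring cut, both C2–O bonds, gives a ketone with C3 alpha to it. Cutting only C2–O_A gives an arylidene enol ether that still has to be made. The chosen cut leaves O_B–C2 in place, so 16 is the exocyclic enol ether of ring B and the iodophenol 5 brings aryl A and O_A together. The forward reaction must put the aryl on C1 and the oxygen on C2, then settle the spiro centre by equilibration of epimer 17.

**16 to 14 + 4 (key).** Ring B is cut at C3–C(aryl B) and C2–O_B. This reveals a propargylic electrophile 14 and the symmetric phenol 4, whose two ring CH positions are equivalent. Only the ortho-to-acyl hydroxyl lies next to the new bond, because the para oxygen is benzylated. The precursor is acyclic at C1–C3 and racemic; the forward reaction must set C3 by catalyst control and close ring B 5-exo.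

**14 to 13, 11, then 9 + 6.** Ring C is cut at C6–C(aryl C) and C5–O_C: a Sonogashira coupling of iodophenol 6 with the free alkyne of 9, then 5-endo-dig closure. Doing this early puts the one regiochemical question of ring C (para against ortho hydroxyl) on cheap material. Ester 14 follows from 11 by benzylation and desilylation (13) and acylation.

**9 to 7 + 8; 4, 5, 6 to 3; 3 to 1 + 2.** The diynol 9 is cut at C3–C4 into the silylated ynal 7 and propargyl bromide 8. The three aryl partners 4, 5 and 6 all come from ketone 3, itself from phloroglucinol 1 and acid chloride 2. The para hydroxyl of 3 is the most acidic, so it is benzylated first (4); iodination then goes to one of two equivalent positions (5, 6).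

## Roads not taken

**Alternative 1:** (the obvious one) Cut both C2–O bonds to a keto-bisphenol A3 and close the spiroketal with acid. A3 would come from the symmetric 1,3-diarylpropan-2-one A1 by C3-alkylation of its polyanion with the benzofuranylmethyl bromide A2, or from an oxazolidinone-auxiliary alkylation at the acid oxidation level. In A3, C3 is alpha to a ketone and benzylic to an electron-rich ring, so any enantiomeric excess is at risk in base (enolization) and in acid (loss of H3 from the ring B lactol with aromatization). No catalytic asymmetric alkylation is established for such a tertiary alpha-aryl ketone, and the auxiliary route is long and linear. The chosen plan never has a carbonyl at C2.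

**Alternative 2:** (biomimetic) Read C2 and C5 as a 1,4-diketone. Oxidize the symmetric 2,5-bis(arylmethyl)furan A4 to the (E)-enedione A5, add a third acylphloroglucinol by conjugate Friedel–Crafts reaction, and let the three phenols close. This is the shortest route on paper, but the two identical ends must close differently, through the ortho oxygen at C2 and the para oxygen at C5, so no single protecting pattern serves both. With free ortho phenols each ketone of A5 would also be consumed by its own cyclodehydration before the intermolecular addition. The adduct again has C3 alpha to a ketone.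

**Alternative 3:** Attach all three aryl groups to the diyne first and close everything at once: gold-catalysed triple cycloisomerization of the diyne-triphenol A6. O_A can add to C2 by 5-endo closure before O_B does, which aromatizes ring A; the spiroketal would then need a dearomatizing protonation, the step known to be hard for acyl-bearing phenols. A6 also needs the uncyclized propargylic phenol and two couplings with extra phenol protection. The chosen plan fixes the order O_B first, then C1–aryl A together with O_A, by construction.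

Key step: step 9

**Remarks on the chemistry.** Phloroglucinol 1, acid chloride 2, ynal 7 and bromide 8 are taken as commercial. The natural relative configuration (C4 and O_A cis on ring B) is assumed to be the more stable spiro epimer, because the C4 substituent then eclipses an oxygen, not the C1 methylene.

## Steps

Step 1
Reactants: 1 phloroglucinol; 2 3-methylbutanoyl chloride
Product: 3 3-methyl-1-(2,4,6-trihydroxyphenyl)butan-1-one
Conditions: AlCl3 (3.5 equiv), PhNO2, 65 °C; aq. HCl work-up
Reagents that add atoms: none
Why: Friedel–Crafts C-acylation of phloroglucinol; the first acyl group deactivates the ring, so mono-acylation should dominate.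

Step 2
Reactants: 3
Product: 4 1-[4-(benzyloxy)-2,6-dihydroxyphenyl]-3-methylbutan-1-one
Conditions: BnBr (1.0 equiv), K2CO3 (1.05 equiv), acetone, 0 °C to rt
Reagents that add atoms: benzyl bromide, BrCc1ccccc1
Why: Williamson etherification; the para hydroxyl is the most acidic and the only one not engaged by the acyl group, so it should be alkylated first.

Step 3
Reactants: 4
Product: 5 1-[4-(benzyloxy)-2,6-dihydroxy-3-iodophenyl]-3-methylbutan-1-one
Conditions: NIS (1.0 equiv), MeCN, −20 to 0 °C
Reagents that add atoms: N-iodosuccinimide, O=C1CCC(=O)N1I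
Why: Electrophilic aromatic iodination; the two free ring positions of 4 are equivalent, so one equivalent should give a single mono-iodide with a free ortho-to-acyl hydroxyl next to iodine.

Step 4
Reactants: 3
Product: 6 3-methyl-1-(2,4,6-trihydroxy-3-iodophenyl)butan-1-one
Conditions: NIS (1.0 equiv), MeCN, −30 °C
Reagents that add atoms: N-iodosuccinimide, O=C1CCC(=O)N1I
Why: Electrophilic iodination at one of two equivalent positions of 3; low temperature and one equivalent should hold it at the mono-iodide.

Step 5
Reactants: 7 3-(trimethylsilyl)prop-2-ynal; 8 3-bromoprop-1-yne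
Product: 9 rac-1-(trimethylsilyl)hexa-1,5-diyn-3-ol
Conditions: Zn dust (activated), THF, 0 °C to rt; sat. aq. NH4Cl
Reagents that add atoms: none
Why: Barbier propargylation; the allenylzinc adds by allylic transposition to give the homopropargylic alcohol, which holds all six chain carbons with C1 silylated and C6 free; the racemic carbinol is acceptable because step 9 is enantioconvergent.

Step 6
Reactants: 9; 6
Product: 11 rac-1-{4,6-dihydroxy-2-[2-hydroxy-4-(trimethylsilyl)but-3-yn-1-yl]-1-benzofuran-5-yl}-3-methylbutan-1-one, via alkynylphenol 10 (not isolated)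
Conditions: Pd(PPh3)2Cl2 (3 mol %), CuI (5 mol %), Et3N (3 equiv), DMF, rt to 60 °C, argon
Reagents that add atoms: none
Why: Sonogashira coupling at the only free terminal alkyne, then 5-endo-dig closure of the ortho-alkynylphenol; the para hydroxyl is the most acidic and is ionized first by the amine, so ring C should close through it (O_C para to the acyl group).

Step 7
Reactants: 11
Product: 13 rac-1-[4,6-bis(benzyloxy)-2-(2-hydroxybut-3-yn-1-yl)-1-benzofuran-5-yl]-3-methylbutan-1-one, via silyl dibenzyl ether 12 (not isolated)
Conditions: BnBr (2.5 equiv), K2CO3 (3 equiv), DMF, 60 °C; then MeOH, rt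
Reagents that add atoms: benzyl bromide, BrCc1ccccc1
Why: Williamson etherification of both acyl-flanking phenols under forcing carbonate conditions (the secondary alcohol is not alkylated by carbonate), then carbonate/methanol protodesilylation of the alkyne in the same flask.

Step 8
Reactants: 13
Product: 14 rac-1-[4,6-bis(benzyloxy)-5-(3-methylbutanoyl)-1-benzofuran-2-yl]but-3-yn-2-yl pentafluorobenzoate
Conditions: C6F5COCl (1.2 equiv), Et3N, DMAP (cat.), CH2Cl2, 0 °C
Reagents that add atoms: pentafluorobenzoyl chloride, O=C(Cl)c1c(F)c(F)c(F)c(F)c1F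
Why: O-acylation of the propargylic alcohol; the electron-poor benzoate is the leaving group that lets an aliphatic propargylic ester ionize at low temperature in step 9.

Step 9
Reactants: 14; 4 (2 equiv)
Product: 16 1-[(3S)-4-(benzyloxy)-3-{[4,6-bis(benzyloxy)-5-(3-methylbutanoyl)-1-benzofuran-2-yl]methyl}-6-hydroxy-2-methylidene-2,3-dihydro-1-benzofuran-7-yl]-3-methylbutan-1-one, via propargylic phenol 15 (not isolated)
Conditions: Cu(OTf)2 (5 mol %), chiral tridentate P,N,N ketimine ligand (5.5 mol %; Ph-pybox as second choice), iPr2NEt (1.2 equiv), MeOH, −20 °C to rt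
Reagents that add atoms: none
Why: Copper-catalysed enantioconvergent propargylic Friedel–Crafts alkylation followed by cycloisomerization (formal [3+2] annulation), a reaction type established for electron-rich phenols and naphthols with propargylic esters. The copper acetylide of 14 expels pentafluorobenzoate to give a copper allenylidene in which C3 is planar, so both enantiomers of 14 pass through one intermediate. The phenoxide of 4 attacks C3 with the ring carbon that is ortho to one phenoxide oxygen and para to the other, giving 15 after protonation. C3 is the only new stereocentre and is set in this C–C bond formation by the chiral ligand on copper (catalyst control; the ligand enantiomer that leads to the S product is used). Ring B then closes by 5-exo-dig attack of the adjacent hydroxyl O_B on the copper-activated C2, leaving the exocyclic C1=C2 enol ether. The step needs C- over O-propargylation (the acyl-conjugated phenoxide is a soft carbon nucleophile), mono-alkylation (4 in excess, two equivalent positions), closure through the ortho oxygen only (the para oxygen is benzylated) and an exocyclic double bond that stays put (amine base, no acid, low temperature; 16 is purified on base-washed silica).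

Step 10
Reactants: 16; 5 (1.2 equiv)
Product: 18 (2R,3S)-4,4'-bis(benzyloxy)-3-{[4,6-bis(benzyloxy)-5-(3-methylbutanoyl)-1-benzofuran-2-yl]methyl}-6,6'-dihydroxy-7,7'-bis(3-methylbutanoyl)-3H,3'H-2,2'-spirobi[1-benzofuran], via spiro epimer 17 (not isolated)
Conditions: Pd(OAc)2 (10 mol %), PPh3 (20 mol %), Ag2CO3 (1.5 equiv), acetone, 50 °C, dark; filter; then CSA (5 mol %), CH2Cl2, 0 °C
Reagents that add atoms: none
Why: Proposed new method: oxidative addition of 5 to zerovalent palladium and iodide abstraction by silver give an aryl–palladium cation that should insert the exocyclic enol ether with aryl A on the unsubstituted C1; the resulting tertiary alpha-oxygenated alkylpalladium at C2 is a masked oxocarbenium ion and should be captured by the ortho phenoxide O_A, closing ring A and returning zerovalent palladium; the closest known reactions are the Heck-type oxyarylation of chromenes and endocyclic enol ethers with ortho-iodophenols and the heteroannulation of ortho-iodophenols with dienes, not yet shown on an exocyclic enol ether to give a spiroketal; the spiro centre C2 is then set under thermodynamic control relative to C3 by CSA (17 to 18, C4 cis to O_A), and only the ortho oxygens can take part because the para oxygens are benzylated.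

Step 11
Reactants: 18
Product: 19 (2R,3S)-3-{[4,6-dihydroxy-5-(3-methylbutanoyl)-1-benzofuran-2-yl]methyl}-4,4',6,6'-tetrahydroxy-7,7'-bis(3-methylbutanoyl)-3H,3'H-2,2'-spirobi[1-benzofuran] (CNP0169640.1)
Conditions: H2 (1 atm), Pd/C (10 %), EtOAc, rt, monitored and stopped at full debenzylation
Reagents that add atoms: none
Why: Hydrogenolysis of four aryl benzyl ethers under neutral conditions, so the free spiroketal never meets acid; the acyl-conjugated aryl ketones and the electron-rich benzofuran should be inert at one atmosphere.

## Compound list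

1 | phloroglucinol | Oc1cc(O)cc(O)c1 | starting material
2 | 3-methylbutanoyl chloride | CC(C)CC(Cl)=O | starting material
3 | 3-methyl-1-(2,4,6-trihydroxyphenyl)butan-1-one | CC(C)CC(=O)c1c(O)cc(O)cc1O | intermediate
4 | 1-[4-(benzyloxy)-2,6-dihydroxyphenyl]-3-methylbutan-1-one | CC(C)CC(=O)c1c(O)cc(OCc2ccccc2)cc1O | intermediate
5 | 1-[4-(benzyloxy)-2,6-dihydroxy-3-iodophenyl]-3-methylbutan-1-one | CC(C)CC(=O)c1c(O)c(I)c(OCc2ccccc2)cc1O | intermediate
6 | 3-methyl-1-(2,4,6-trihydroxy-3-iodophenyl)butan-1-one | CC(C)CC(=O)c1c(O)c(I)c(O)cc1O | intermediate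
7 | 3-(trimethylsilyl)prop-2-ynal | C[Si](C)(C)C#CC=O | starting material
8 | 3-bromoprop-1-yne | BrCC#C | starting material
9 | rac-1-(trimethylsilyl)hexa-1,5-diyn-3-ol | C[Si](C)(C)C#CC(O)CC#C | intermediate
10 | rac-3-methyl-1-{2,4,6-trihydroxy-3-[4-hydroxy-6-(trimethylsilyl)hexa-1,5-diyn-1-yl]phenyl}butan-1-one | CC(C)CC(=O)c1c(O)cc(O)c(C#CCC(O)C#C[Si](C)(C)C)c1O | intermediate (not isolated)
11 | rac-1-{4,6-dihydroxy-2-[2-hydroxy-4-(trimethylsilyl)but-3-yn-1-yl]-1-benzofuran-5-yl}-3-methylbutan-1-one | CC(C)CC(=O)c1c(O)cc2oc(CC(O)C#C[Si](C)(C)C)cc2c1O | intermediate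
12 | rac-1-{4,6-bis(benzyloxy)-2-[2-hydroxy-4-(trimethylsilyl)but-3-yn-1-yl]-1-benzofuran-5-yl}-3-methylbutan-1-one | CC(C)CC(=O)c1c(OCc3ccccc3)cc2oc(CC(O)C#C[Si](C)(C)C)cc2c1OCc1ccccc1 | intermediate (not isolated)
13 | rac-1-[4,6-bis(benzyloxy)-2-(2-hydroxybut-3-yn-1-yl)-1-benzofuran-5-yl]-3-methylbutan-1-one | CC(C)CC(=O)c1c(OCc3ccccc3)cc2oc(CC(O)C#C)cc2c1OCc1ccccc1 | intermediate
14 | rac-1-[4,6-bis(benzyloxy)-5-(3-methylbutanoyl)-1-benzofuran-2-yl]but-3-yn-2-yl pentafluorobenzoate | CC(C)CC(=O)c1c(OCc3ccccc3)cc2oc(CC(OC(=O)c3c(F)c(F)c(F)c(F)c3F)C#C)cc2c1OCc1ccccc1 | intermediate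
15 | 1-[4-(benzyloxy)-3-{(2R)-1-[4,6-bis(benzyloxy)-5-(3-methylbutanoyl)-1-benzofuran-2-yl]but-3-yn-2-yl}-2,6-dihydroxyphenyl]-3-methylbutan-1-one (same spatial arrangement as C3 of 19; the descriptor differs by CIP ranking only) | C#C[C@@H](Cc1cc2c(OCc3ccccc3)c(C(=O)CC(C)C)c(OCc3ccccc3)cc2o1)c1c(O)c(C(=O)CC(C)C)c(O)cc1OCc1ccccc1 | intermediate (not isolated)
16 | 1-[(3S)-4-(benzyloxy)-3-{[4,6-bis(benzyloxy)-5-(3-methylbutanoyl)-1-benzofuran-2-yl]methyl}-6-hydroxy-2-methylidene-2,3-dihydro-1-benzofuran-7-yl]-3-methylbutan-1-one | C=C1Oc2c(C(=O)CC(C)C)c(O)cc(OCc3ccccc3)c2[C@@H]1Cc1cc2c(OCc3ccccc3)c(C(=O)CC(C)C)c(OCc3ccccc3)cc2o1 | intermediate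
17 | (2S,3S) spiro epimer of 18 | CC(C)CC(=O)c1c(O)cc(OCc3ccccc3)c2c1O[C@@]1(C2)Oc2c(C(=O)CC(C)C)c(O)cc(OCc3ccccc3)c2[C@@H]1Cc1cc2c(OCc3ccccc3)c(C(=O)CC(C)C)c(OCc3ccccc3)cc2o1 | intermediate (not isolated)
18 | (2R,3S)-4,4'-bis(benzyloxy)-3-{[4,6-bis(benzyloxy)-5-(3-methylbutanoyl)-1-benzofuran-2-yl]methyl}-6,6'-dihydroxy-7,7'-bis(3-methylbutanoyl)-3H,3'H-2,2'-spirobi[1-benzofuran] | CC(C)CC(=O)c1c(O)cc(OCc3ccccc3)c2c1O[C@]1(C2)Oc2c(C(=O)CC(C)C)c(O)cc(OCc3ccccc3)c2[C@@H]1Cc1cc2c(OCc3ccccc3)c(C(=O)CC(C)C)c(OCc3ccccc3)cc2o1 | intermediate
19 | (2R,3S)-3-{[4,6-dihydroxy-5-(3-methylbutanoyl)-1-benzofuran-2-yl]methyl}-4,4',6,6'-tetrahydroxy-7,7'-bis(3-methylbutanoyl)-3H,3'H-2,2'-spirobi[1-benzofuran] | CC(C)CC(=O)c1c(O)cc(O)c2c1O[C@]1(C2)Oc2c(C(=O)CC(C)C)c(O)cc(O)c2[C@@H]1Cc1cc2c(O)c(C(=O)CC(C)C)c(O)cc2o1 | target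

## Step count and least certain steps

Total: 11 steps. Longest linear sequence: 8 steps (1, 4, 6, 7, 8, 9, 10, 11).

**Step 10 (proposed new method).** The tertiary alkylpalladium at C2 has a syn hydrogen on C3. The likeliest failure is beta-hydride elimination towards C3, or palladium-hydride migration of the exocyclic double bond into ring B. Either aromatizes ring B and erases the C3 stereocentre. A second risk is slow loss of H3 during the acid equilibration.

Fallback, by known reactions, from 15 and 5 back to 18:
- Step 9 is quenched cold with Ac2O/DMAP, so that 15 is trapped before ring closure as the diacetate F1.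
- 5 is converted with MOMCl/NaH into the bis(methoxymethyl) ether F2.
- Sonogashira coupling of F1 with F2 gives the diarylalkyne F3.
- K2CO3/MeOH frees only the ring B phenols; O_B then adds 5-exo-dig (with (Ph3P)AuCl/AgOTf if base alone is slow) to give the (Z)-arylidene enol ether F4.
- CSA in MeOH/CH2Cl2 removes the methoxymethyl groups and closes ring A onto the enol ether, giving 18 by way of 17.

In this sequence no metal is bound to C2, and O_A stays masked until O_B is in place.

**Step 9 (key step).** The likeliest failure is poor facial discrimination at the copper allenylidene, because the ester is aliphatic (homobenzylic), together with proton loss from C4 giving elimination in place of substitution. Fallback, from 14 and 4 back to 16: give up catalyst control. An achiral copper catalyst (CuI, 2,2'-bipyridine, iPr2NEt, MeOH, −20 °C) would give the racemate of 16, formed through the enantiomeric propargylic phenol F5 alongside 15. Chromatography on a chiral stationary phase under neutral conditions would then separate 16 from its enantiomer F6, and 16 rejoins the route at step 10.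

**Step 6.** The likeliest failure is ring closure through the ortho-to-acyl hydroxyl and not the para one, since both flank the alkyne and the acyl group can chelate only one of its two ortho hydroxyls. Fallback, from 3 back to 12, with the regiochemistry enforced by protection:
- 3 with MOMCl (1 equiv)/iPr2NEt gives the para methoxymethyl ether F7.
- BnBr/K2CO3/DMF gives the dibenzyl ether F8.
- HCl/MeOH frees the para phenol F9.
- NIS gives the iodide F10, in which only the para hydroxyl is free next to iodine.
- Sonogashira coupling and closure of F10 with 9 gives 12 directly, which is desilylated as in the second half of step 7.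

## Further compounds

F1 | step 10 | 2-{(2R)-1-[4,6-bis(benzyloxy)-5-(3-methylbutanoyl)-1-benzofuran-2-yl]but-3-yn-2-yl}-3-(benzyloxy)-6-(3-methylbutanoyl)-1,5-phenylene diacetate (diacetate of 15) | C#C[C@@H](Cc1cc2c(OCc3ccccc3)c(C(=O)CC(C)C)c(OCc3ccccc3)cc2o1)c1c(OC(C)=O)c(C(=O)CC(C)C)c(OC(C)=O)cc1OCc1ccccc1
F2 | step 10 | 1-[4-(benzyloxy)-3-iodo-2,6-bis(methoxymethoxy)phenyl]-3-methylbutan-1-one | CC(C)CC(=O)c1c(OCOC)c(I)c(OCc2ccccc2)cc1OCOC
F3 | step 10 | diarylalkyne from F1 and F2 (ring A as bis(methoxymethyl) ether, ring B as diacetate, C3 as in 15) | CC(C)CC(=O)c1c(OCOC)cc(OCc2ccccc2)c(C#C[C@@H](Cc2cc3c(OCc4ccccc4)c(C(=O)CC(C)C)c(OCc4ccccc4)cc3o2)c2c(OC(C)=O)c(C(=O)CC(C)C)c(OC(C)=O)cc2OCc2ccccc2)c1OCOC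
F4 | step 10 | (Z)-2-arylidene-2,3-dihydrobenzofuran (ring B closed, (3S), ring A as bis(methoxymethyl) ether) | CC(C)CC(=O)c1c(OCOC)cc(OCc2ccccc2)c(/C=C2\Oc3c(C(=O)CC(C)C)c(O)cc(OCc4ccccc4)c3[C@@H]2Cc2cc3c(OCc4ccccc4)c(C(=O)CC(C)C)c(OCc4ccccc4)cc3o2)c1OCOC
F5 | step 9 | enantiomer of 15 | C#C[C@H](Cc1cc2c(OCc3ccccc3)c(C(=O)CC(C)C)c(OCc3ccccc3)cc2o1)c1c(O)c(C(=O)CC(C)C)c(O)cc1OCc1ccccc1
F6 | step 9 | enantiomer of 16 ((3R)) | C=C1Oc2c(C(=O)CC(C)C)c(O)cc(OCc3ccccc3)c2[C@H]1Cc1cc2c(OCc3ccccc3)c(C(=O)CC(C)C)c(OCc3ccccc3)cc2o1
F7 | step 6 | 1-[2,6-dihydroxy-4-(methoxymethoxy)phenyl]-3-methylbutan-1-one | CC(C)CC(=O)c1c(O)cc(OCOC)cc1O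
F8 | step 6 | 1-[2,6-bis(benzyloxy)-4-(methoxymethoxy)phenyl]-3-methylbutan-1-one | CC(C)CC(=O)c1c(OCc2ccccc2)cc(OCOC)cc1OCc1ccccc1
F9 | step 6 | 1-[2,6-bis(benzyloxy)-4-hydroxyphenyl]-3-methylbutan-1-one | CC(C)CC(=O)c1c(OCc2ccccc2)cc(O)cc1OCc1ccccc1
F10 | step 6 | 1-[2,6-bis(benzyloxy)-4-hydroxy-3-iodophenyl]-3-methylbutan-1-one | CC(C)CC(=O)c1c(OCc2ccccc2)c(I)c(O)cc1OCc1ccccc1
A1 | alternative 1 | 1,3-bis[6-(benzyloxy)-2,4-dihydroxy-3-(3-methylbutanoyl)phenyl]propan-2-one | O=C(Cc1c(O)c(C(=O)CC(C)C)c(O)cc1OCc1ccccc1)Cc1c(O)c(C(=O)CC(C)C)c(O)cc1OCc1ccccc1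
A2 | alternative 1 | 1-[4,6-bis(benzyloxy)-2-(bromomethyl)-1-benzofuran-5-yl]-3-methylbutan-1-one | CC(C)CC(=O)c1c(OCc3ccccc3)cc2oc(CBr)cc2c1OCc1ccccc1
A3 | alternative 1 | C3-alkylated keto-bisphenol (open form of 18, C3 as in 19) | O=C(Cc1c(O)c(C(=O)CC(C)C)c(O)cc1OCc1ccccc1)[C@@H](Cc1cc2c(OCc3ccccc3)c(C(=O)CC(C)C)c(OCc3ccccc3)cc2o1)c1c(O)c(C(=O)CC(C)C)c(O)cc1OCc1ccccc1
A4 | alternative 2 | 2,5-bis{[2,4,6-trihydroxy-3-(3-methylbutanoyl)phenyl]methyl}furan | CC(C)CC(=O)c1c(O)cc(O)c(Cc2ccc(Cc3c(O)cc(O)c(C(=O)CC(C)C)c3O)o2)c1O
A5 | alternative 2 | (E)-1,6-bis[2,4,6-trihydroxy-3-(3-methylbutanoyl)phenyl]hex-3-ene-2,5-dione | CC(C)CC(=O)c1c(O)cc(O)c(CC(=O)/C=C/C(=O)Cc2c(O)cc(O)c(C(=O)CC(C)C)c2O)c1O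
A6 | alternative 3 | 3-aryl-1,6-diarylhexa-1,5-diyne triphenol (aryl A and aryl B as para benzyl ethers, aryl C free, C3 as in 15) | CC(C)CC(=O)c1c(O)cc(OCc2ccccc2)c(C#C[C@@H](CC#Cc2c(O)cc(O)c(C(=O)CC(C)C)c2O)c2c(O)c(C(=O)CC(C)C)c(O)cc2OCc2ccccc2)c1O
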